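The seven-membered ring C5–C6–C7–C8–C9–C10–C11 has an oxygen on C7 next to the gem-dimethyl carbon C6, which is bonded to the cyclobutane carbon C5: the retron of a semipinacol ring enlargement. Atoms are numbered as in longipinane (C1 ketone, C6 CMe2, C7 tiglate carbon, C9 senecioate carbon, C10 C–CH3, C11 cyclobutane CH beside C1). The route builds the tricycle that lacks C6 (six-membered ring C5–C7–C8–C9–C10–C11) from a catalytic asymmetric quinone Diels–Alder adduct by an enolate alkylation that closes the cyclobutane. Addition of a 2-(phenylselanyl)prop-2-yl anion to the C7 ketone and a silver-induced 1,2-shift of C5 from C7 to C6 then insert C6, create the quaternary centre and the C7 ketone, and enlarge the ring in one operation.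

Key step: step 12

Numbering: every intermediate carries the longipinane numbers of the target: C1 (ring ketone), C2=C3 (C3 bears the vinyl methyl), C4 and C5 (cyclobutane CH), C6 (CMe2), C7, C8 (CH2), C9, C10 (C–CH3), C11 (cyclobutane CH next to C1).
Assumption: the chiral catalysts of steps 2 and 8 are taken to deliver the faces drawn; if either gives the opposite sense, the mirror-image ligand is used.

Step 1
Reactants: 1 (E)-pent-3-en-2-one
Product: 2 (E)-2-(tert-butyldimethylsilyloxy)penta-1,3-diene
Conditions: TBSOTf, Et3N, Et2O, 0 °C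
Reagents that add atoms: tert-butyldimethylsilyl trifluoromethanesulfonate, CC(C)(C)[Si](C)(C)OS(=O)(=O)C(F)(F)F
Why: Soft enolisation of the methyl ketone and O-silylation (silyl dienol ether formation) should give the 2-silyloxydiene with the E alkene untouched.

Step 2
Reactants: 2 (E)-2-(tert-butyldimethylsilyloxy)penta-1,3-diene; 3 2-methoxy-5-methyl-1,4-benzoquinone
Product: 4 cis-fused Diels–Alder adduct (C5 and C9 ketones; C7-methoxy C7=C8 alkene; C10 methyl cis to H-4; silyl enol ether C1=C2; C3 methyl trans to H-4)
Conditions: (R)-BINOL, TiCl2(OiPr)2 (20 mol %), 4 Å MS, toluene, −40 °C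
Reagents that add atoms: none
Why: Catalytic asymmetric Diels–Alder reaction in which titanium, chelated between the methoxy oxygen and the neighbouring carbonyl, activates that carbonyl so that the nucleophilic CH2 terminus of the diene (C11) bonds to the methyl-bearing carbon C10 while the methoxy-deactivated alkene stays untouched; the endo transition state gives the cis ring fusion and the ligand sets C10 and C4.

Step 3
Reactants: 4 cis-fused Diels–Alder adduct
Product: 5 C5 alcohol of 4 (hydroxyl on the concave face, cis to the C4–C3 and C10–C11 bonds)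
Conditions: NaBH4, CeCl3·7H2O, MeOH/CH2Cl2, −78 °C
Reagents that add atoms: none
Why: Luche 1,2-reduction should take the cross-conjugated C5 ketone and leave the much less electrophilic vinylogous ester carbonyl C9 alone, hydride entering from the convex face of the cis-fused bicycle.

Step 4
Reactants: 5 C5 alcohol
Product: 6 hydroxy enone (C1 ketone with C2=C3 alkene; C5 hydroxyl; C9 vinylogous ester)
Conditions: Pd(OAc)2 (1.1 equiv), MeCN, 25 °C
Reagents that add atoms: none
Why: Saegusa–Ito oxidation of the silyl enol ether gives the C1 enone with the alkene at C2=C3, which removes the C3 stereocentre and leaves C11 as the only enolisable carbon next to C1.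

Step 5
Reactants: 6 hydroxy enone
Product: 7 C5 bromide (bromine on the convex face, trans to the C10–C11 bond)
Conditions: CBr4, PPh3, CH2Cl2, 0 °C
Reagents that add atoms: tetrabromomethane, BrC(Br)(Br)Br
Why: Appel reaction with SN2 inversion should place the leaving group anti to the side from which C11 must later attack.

Step 6
Reactants: 7 C5 bromide
Product: 9 tricyclic methoxy bis-enone (cyclobutane C4–C5–C11–C10; C1 ketone with C2=C3; C9 ketone with C7-methoxy C7=C8), via lithium enolate 8 (not isolated)
Conditions: LiN(iPr)2 (1.1 equiv), THF, −78 to 0 °C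
Reagents that add atoms: none
Why: Intramolecular enolate alkylation: kinetic α′-deprotonation of the enone at C11 and 4-exo-tet SN2 displacement with inversion at C5, as in the keto-sulfonate closures of cis-decalins to copaene-type tricyclo[4.4.0.0(2,7)]decanones; O-alkylation would need a bridgehead enol ether, and the cis ring fusion fixes the configuration of C11 and C5.

Step 7
Reactants: 9 tricyclic methoxy bis-enone
Product: 11 tricyclic hydroxy enone (C7 ketone with C8=C9 alkene; C1 hydroxyl syn to C10; C2=C3 alkene), via diol 10 (not isolated)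
Conditions: iBu2AlH (3 equiv), CH2Cl2, −78 °C; then 0.5 M HCl, THF, 0 °C
Reagents that add atoms: water, O
Why: 1,2-Reduction of both carbonyls (hydride at C1 from the side of the C5 bridge, away from the C10 methyl) followed by Stork–Danheiser transposition of the 3-methoxy allylic alcohol moves the ring carbonyl from C9 to C7, where the ring enlargement needs it, and leaves C1 masked as an allylic alcohol.

Step 8
Reactants: 11 tricyclic hydroxy enone
Product: 13 dihydroxy ketone (C7 ketone; C9 hydroxyl on the face toward C11; C1 hydroxyl), via pinacol boronate 12 (not isolated)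
Conditions: CuCl (5 mol %), NaOtBu, (R)-DTBM-SEGPHOS, B2pin2, MeOH, THF, 0 °C; then H2O2, NaHCO3, H2O
Reagents that add atoms: hydrogen peroxide, OO
Why: Copper-catalysed enantioselective conjugate borylation followed by oxidation with retention; the two faces of the C8=C9 alkene differ only in remote groups (C1 side against C3 side), so the ligand and not the substrate should decide the configuration at C9.

Step 9
Reactants: 13 dihydroxy ketone
Product: 14 bis(tert-butyldimethylsilyl) ether of 13
Conditions: TBSOTf, 2,6-lutidine, CH2Cl2, −40 to 0 °C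
Reagents that add atoms: tert-butyldimethylsilyl trifluoromethanesulfonate, CC(C)(C)[Si](C)(C)OS(=O)(=O)C(F)(F)F
Why: Silylation of both hydroxyls protects the β-hydroxy ketone against retro-aldol cleavage and the allylic alcohol against deprotonation in the organolithium addition.

Step 10
Reactants: 15 acetone
Product: 16 2,2-bis(phenylselanyl)propane
Conditions: PhSeH, ZnCl2 (cat.), CH2Cl2, 25 °C
Reagents that add atoms: benzeneselenol, [SeH]c1ccccc1
Why: Lewis-acid-catalysed selenoketalisation of the ketone.

Step 11
Reactants: 14 bis(tert-butyldimethylsilyl) ether; 16 2,2-bis(phenylselanyl)propane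
Product: 18 C7 tertiary alcohol carrying the 2-(phenylselanyl)prop-2-yl group (drawn with the new carbon group anti to the C9 silyl ether), via 2-lithio-2-(phenylselanyl)propane 17 (not isolated)
Conditions: 16, n-BuLi, THF, −78 °C; then 14, −78 °C; H2O
Reagents that add atoms: none
Why: Selenium–lithium exchange gives the α-selenoalkyllithium, a weakly basic tertiary carbanion that adds to hindered enolisable ketones (1,2-addition); the configuration of the new carbinol centre is of no consequence because C7 becomes trigonal in the next step.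

Step 12
Reactants: 18 C7 tertiary alcohol carrying the 2-(phenylselanyl)prop-2-yl group
Product: 19 1,9-bis(tert-butyldimethylsilyloxy)longipin-2-en-7-one
Conditions: AgBF4, basic Al2O3, CH2Cl2, 0 to 25 °C
Reagents that add atoms: none
Why: Silver binds the selenium of 18, the C6–Se bond ionises toward a tertiary cation (or leaves in concert) and the C5–C7 bond anti to it shifts from C7 to C6 while the hydroxyl oxygen becomes the C7 carbonyl. The closest known reaction type is the ring enlargement of β-hydroxyalkyl selenides to α,α-dialkyl cycloalkanones, a semipinacol rearrangement of the Tiffeneau–Demjanov kind. No ring is closed: the two six-membered rings that share the C5–C7 bond, among them C5–C7–C8–C9–C10–C11, each take up C6 and become the seven-membered rings of the target, with the cyclobutane and both silyl ethers untouched. No stereocentre is formed, since C5 migrates with retention, C6 is not stereogenic and C7 becomes trigonal, so any mixture of C7 epimers of 18 converges. The step needs migration of the cyclobutyl methine C5 and not of the C8 methylene, and rearrangement instead of oxirane closure: the higher migratory aptitude of the more substituted carbon, the fully substituted cationic centre and the base-free medium should secure both, and keeping the leaving group on C6 keeps positive charge away from C7, where a cyclobutylcarbinyl cation would open the four-membered ring.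

Step 13
Reactants: 19 1,9-bis(tert-butyldimethylsilyloxy)longipin-2-en-7-one
Product: 20 1,9-dihydroxylongipin-2-en-7-one
Conditions: HF·pyridine, THF, 0 to 25 °C
Reagents that add atoms: none
Why: Desilylation with a weakly acidic fluoride source frees both hydroxyls without the β-elimination or retro-aldol cleavage that a basic fluoride could cause.

Step 14
Reactants: 20 1,9-dihydroxylongipin-2-en-7-one
Product: 21 9-hydroxylongipin-2-ene-1,7-dione
Conditions: MnO2, CH2Cl2, 25 °C
Reagents that add atoms: none
Why: MnO2 oxidation is selective for the allylic C1 alcohol and should restore the C1 enone while the saturated C9 carbinol stays.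

Step 15
Reactants: 21 9-hydroxylongipin-2-ene-1,7-dione
Product: 23 7-hydroxy-9-(3-methylbut-2-enoyloxy)longipin-2-en-1-one (O-7 on the face toward C4; O-9 on the face toward C11), via hemiacetal 22 (not isolated)
Conditions: SmI2 (0.3 equiv), 3-methylbut-2-enal (6 equiv), THF, −10 °C
Reagents that add atoms: 3-methylbut-2-enal, CC(C)=CC=O
Why: Evans–Tishchenko reaction: the samarium-bound hemiacetal on O-9 delivers its hydride to the C7 carbonyl from the face of O-9, which sets C7 anti to C9 and at the same time leaves the senecioate on O-9 only; the C1 enone has no β-hydroxyl and is not reduced.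

Step 16
Reactants: 23 7-hydroxy-9-(3-methylbut-2-enoyloxy)longipin-2-en-1-one
Product: 24 9-(3-methylbut-2-enoyloxy)-7-[(E)-2-methylbut-2-enoyloxy]longipin-2-en-1-one (target)
Conditions: (E)-2-methylbut-2-enoyl chloride, Et3N, DMAP (cat.), CH2Cl2, 40 °C
Reagents that add atoms: (E)-2-methylbut-2-enoyl chloride, C/C=C(\C)C(Cl)=O
Why: DMAP-catalysed acylation of the remaining hindered secondary alcohol; the tiglate is the stable E isomer, so no geometric isomerisation is expected.

Compound list
1 | (E)-pent-3-en-2-one | C/C=C/C(C)=O | starting material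
2 | (E)-2-(tert-butyldimethylsilyloxy)penta-1,3-diene | C=C(O[Si](C)(C)C(C)(C)C)/C=C/C | intermediate
3 | 2-methoxy-5-methyl-1,4-benzoquinone | COC1=CC(=O)C(C)=CC1=O | starting material
4 | cis-fused Diels–Alder adduct (C5, C9 ketones; 7-methoxy C7=C8; silyl enol ether C1=C2; C10 methyl cis to H-4; C3 methyl trans to H-4) | COC1=CC(=O)[C@@]2(C)CC(O[Si](C)(C)C(C)(C)C)=C[C@@H](C)[C@H]2C1=O | intermediate
5 | C5 alcohol of 4 (hydroxyl on the concave face) | COC1=CC(=O)[C@@]2(C)CC(O[Si](C)(C)C(C)(C)C)=C[C@@H](C)[C@H]2[C@H]1O | intermediate
6 | hydroxy enone (C1 ketone, C2=C3; C5 hydroxyl; C9 vinylogous ester) | COC1=CC(=O)[C@@]2(C)CC(=O)C=C(C)[C@H]2[C@H]1O | intermediate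
7 | C5 bromide (inverted, bromine on the convex face) | COC1=CC(=O)[C@@]2(C)CC(=O)C=C(C)[C@H]2[C@@H]1Br | intermediate
8 | lithium C11=C1 enolate of 7 | COC1=CC(=O)[C@@]2(C)C=C(O[Li])C=C(C)[C@H]2[C@@H]1Br | intermediate
9 | tricyclic methoxy bis-enone (cyclobutane C4–C5–C11–C10; C1 ketone with C2=C3; C9 ketone with 7-methoxy C7=C8) | COC1=CC(=O)[C@@]2(C)[C@@H]3C(=O)C=C(C)[C@H]2[C@H]13 | intermediate
10 | diol (C1 and C9 carbinols, 7-methoxy C7=C8 enol ether; C9 epimers; C1 hydroxyl syn to C10) | COC1=CC(O)[C@@]2(C)[C@@H]3[C@H](O)C=C(C)[C@H]2[C@H]13 | intermediate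
11 | tricyclic hydroxy enone (C7 ketone, C8=C9; C1 hydroxyl syn to C10) | O=C1C=C[C@@]2(C)[C@@H]3[C@H](O)C=C(C)[C@H]2[C@H]13 | intermediate
12 | C9 pinacol boronate of 11 (boron on the face toward C11) | O=C1C[C@@H](B2OC(C)(C)C(C)(C)O2)[C@@]3(C)[C@@H]4[C@H](O)C=C(C)[C@H]3[C@H]14 | intermediate
13 | dihydroxy ketone (C7 ketone; C9 hydroxyl toward C11; C1 hydroxyl syn to C10) | O=C1C[C@@H](O)[C@@]2(C)[C@@H]3[C@H](O)C=C(C)[C@H]2[C@H]13 | intermediate
14 | bis(tert-butyldimethylsilyl) ether of 13 | O=C1C[C@@H](O[Si](C)(C)C(C)(C)C)[C@@]2(C)[C@@H]3[C@H](O[Si](C)(C)C(C)(C)C)C=C(C)[C@H]2[C@H]13 | intermediate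
15 | acetone | CC(C)=O | starting material
16 | 2,2-bis(phenylselanyl)propane | CC(C)([Se]c1ccccc1)[Se]c1ccccc1 | intermediate
17 | 2-lithio-2-(phenylselanyl)propane | [Li]C(C)(C)[Se]c1ccccc1 | intermediate
18 | C7 tertiary alcohol carrying the 2-(phenylselanyl)prop-2-yl group (hydroxyl on the face toward C11) | CC(C)([Se]c1ccccc1)[C@]1(O)C[C@@H](O[Si](C)(C)C(C)(C)C)[C@@]2(C)[C@@H]3[C@H](O[Si](C)(C)C(C)(C)C)C=C(C)[C@H]2[C@H]13 | intermediate
19 | 1,9-bis(tert-butyldimethylsilyloxy)longipin-2-en-7-one (O-9 toward C11; O-1 syn to C10) | O=C1C[C@@H](O[Si](C)(C)C(C)(C)C)[C@@]2(C)[C@@H]3[C@H](O[Si](C)(C)C(C)(C)C)C=C(C)[C@H]2[C@@H]3C1(C)C | intermediate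
20 | 1,9-dihydroxylongipin-2-en-7-one | O=C1C[C@@H](O)[C@@]2(C)[C@@H]3[C@H](O)C=C(C)[C@H]2[C@@H]3C1(C)C | intermediate
21 | 9-hydroxylongipin-2-ene-1,7-dione | O=C1C[C@@H](O)[C@@]2(C)[C@@H]3C(=O)C=C(C)[C@H]2[C@@H]3C1(C)C | intermediate
22 | hemiacetal of 21 with 3-methylbut-2-enal on O-9 | O=C1C[C@@H](OC(O)C=C(C)C)[C@@]2(C)[C@@H]3C(=O)C=C(C)[C@H]2[C@@H]3C1(C)C | intermediate
23 | 7-hydroxy-9-(3-methylbut-2-enoyloxy)longipin-2-en-1-one (O-7 toward C4, O-9 toward C11) | O[C@@H]1C[C@@H](OC(=O)C=C(C)C)[C@@]2(C)[C@@H]3C(=O)C=C(C)[C@H]2[C@@H]3C1(C)C | intermediate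
24 | 9-(3-methylbut-2-enoyloxy)-7-[(E)-2-methylbut-2-enoyloxy]longipin-2-en-1-one | C/C=C(\C)C(=O)O[C@@H]1C[C@@H](OC(=O)C=C(C)C)[C@@]2(C)[C@@H]3C(=O)C=C(C)[C@H]2[C@@H]3C1(C)C | target

Total step count: 16. Longest linear sequence: 15 steps (steps 1 to 9 and 11 to 16; step 10 is a side branch).

Steps most likely to fail

Step 6 (cyclobutane closure). The lithium enolate may add in conjugate fashion to the β-methoxy enone, or hydrogen bromide may be lost, faster than the strained four-membered ring closes. The fallback sets out from 5 and comes back at 13; it removes the methoxy enone before the closure. Reduction of 5 with iBu2AlH and mild acid hydrolysis (Stork–Danheiser transposition) should give the transposed hydroxy enone with the silyl enol ether intact F1. Saegusa–Ito oxidation gives the bis-enone alcohol F2, and mesylation gives the α-keto methanesulfonate F3, whose C5 centre epimerises through its enol so that either epimer can be displaced. KN(SiMe3)2 then closes the tricyclic dienedione F4. Copper-catalysed boryl addition to the less substituted C8=C9 enone, as in step 8, gives the boronate F5 and, after oxidation, the hydroxy diketone F6. Luche reduction of the C1 enone carbonyl in preference to the saturated C7 ketone returns 13.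

Step 12 (ring enlargement). Oxirane closure may compete with the 1,2-shift, or the silver salt may ionise the allylic silyl ether. The fallback sets out from 14 and comes back at 19 by a β-oxido carbenoid ring enlargement. LiCBr2CH3 (from 1,1-dibromoethane and LiN(iPr)2, −100 °C) adds to 14 to give the dibromo carbinol F7. Two equivalents of n-BuLi remove the hydroxyl proton and exchange one bromine; the carbenoid rearranges with migration of C5 to the lithium enolate of the ring-enlarged 6-methyl ketone F8. Methylation of F8 at C6 with MeI in the same flask gives 19.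

Step 15 (Evans–Tishchenko). Hemiacetal formation and hydride transfer may be slow at the neopentyl ketone with a conjugated aldehyde, and retro-aldol cleavage or reduction of the enone by SmI2 may compete. The fallback sets out from 21 and comes back at 23. Evans–Saksena reduction with Me4NBH(OAc)3 (MeCN/AcOH, −30 °C), directed by the C9 hydroxyl, should give the anti diol F9. 3-Methylbut-2-enoyl chloride with pyridine at −20 °C should then acylate the C9 hydroxyl, the C7 hydroxyl beside the gem-dimethyl carbon being the more hindered, to give 23.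

Further compounds
F1 | step 6 | transposed hydroxy enone (C7 ketone, C8=C9; C5 hydroxyl; silyl enol ether C1=C2) | O=C1C=C[C@@]2(C)CC(O[Si](C)(C)C(C)(C)C)=C[C@@H](C)[C@H]2[C@H]1O
F2 | step 6 | bis-enone alcohol (C1 ketone with C2=C3; C7 ketone with C8=C9; C5 hydroxyl) | O=C1C=C[C@@]2(C)CC(=O)C=C(C)[C@H]2[C@H]1O
F3 | step 6 | C5 methanesulfonate of F2 | O=C1C=C[C@@]2(C)CC(=O)C=C(C)[C@H]2[C@H]1OS(C)(=O)=O
F4 | step 6 | tricyclic dienedione (C1 ketone with C2=C3; C7 ketone with C8=C9) | O=C1C=C[C@@]2(C)[C@@H]3C(=O)C=C(C)[C@H]2[C@H]13
F5 | step 6 | C9 pinacol boronate of F4 | O=C1C[C@@H](B2OC(C)(C)C(C)(C)O2)[C@@]3(C)[C@@H]4C(=O)C=C(C)[C@H]3[C@H]14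
F6 | step 6 | tricyclic 9-hydroxy 1,7-dione (C1 enone kept) | O=C1C[C@@H](O)[C@@]2(C)[C@@H]3C(=O)C=C(C)[C@H]2[C@H]13
F7 | step 12 | C7 tertiary alcohol carrying a 1,1-dibromoethyl group | CC(Br)(Br)[C@]1(O)C[C@@H](O[Si](C)(C)C(C)(C)C)[C@@]2(C)[C@@H]3[C@H](O[Si](C)(C)C(C)(C)C)C=C(C)[C@H]2[C@H]13
F8 | step 12 | lithium C6=C7 enolate of the ring-enlarged 6-methyl ketone | [Li]OC=1C[C@@H](O[Si](C)(C)C(C)(C)C)[C@@]2(C)[C@@H]3[C@H](O[Si](C)(C)C(C)(C)C)C=C(C)[C@H]2[C@@H]3C=1C
F9 | step 15 | 7,9-dihydroxylongipin-2-en-1-one (anti diol; O-7 toward C4, O-9 toward C11) | O[C@@H]1C[C@@H](O)[C@@]2(C)[C@@H]3C(=O)C=C(C)[C@H]2[C@@H]3C1(C)C
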